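**Remark on the chemistry:** compounds 18, 19, 22, 24, 26 and 27 each carry one stereocentre that a later step destroys. It is left undefined in the SMILES, and the mixture is carried forward.

## Retrosynthetic overview

1. End game: Markovnikov hydration of a methallyl group, then removal of a temporary carbinol oxygen on the exocyclic CH2, then Nozaki–Hiyama–Kishi union of chroman aldehyde 13 with enol triflate 25 (bond between the exocyclic carbon and C6 of the hydrindenone).
2. Chroman: the dihydropyran ring is closed in one pot from a 2-(2-chloroaryl)ethyl Grignard reagent and a chiral-pool methyl ketone, forming C2–C3 first and O1–C8a second.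
3. Enabling feature: C2 of the dihydropyran ring is a fully substituted carbinol carbon (O1, CH3, C3, exocyclic CH2) whose oxygen is bonded to aryl carbon C8a, ortho to the ethylene tether C4–C3. It is therefore the carbonyl carbon of a ketone, and its exocyclic CH2 can be raised to an oxygen-bearing stereocentre (a dioxolane) that chelates, directs the addition and is then cut away.
4. Hydrindane: Cu-catalysed conjugate addition to 3-methylcyclohexenone sets C7a. Enolate methylation and intramolecular alkylation close the cyclopentane cis and relay C3a. The ketone is then taken to the 1,3-dione, C5 is allylated and C6 becomes the enol triflate.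
5. Ring order: cyclohexanone (bought) → cyclopentane (step 9); arene (bought) → dihydropyran (step 5); fragments joined in step 15.

Key step: step 5

## Route

Step 1
Reactants: 1 1-bromo-3-methoxy-5-methylbenzene
Product: 3 2-(3-methoxy-5-methylphenyl)ethanol, via arylmagnesium bromide 2 (not isolated)
Conditions: Mg, THF, reflux; then ethylene oxide, CuI (cat.), −20 °C → rt; aq. NH4Cl
Reagents that add atoms: ethylene oxide, C1CO1
Why: Copper-assisted opening of ethylene oxide by an aryl Grignard reagent is a standard two-carbon homologation to a 2-arylethanol.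

Step 2
Reactants: 3 2-(3-methoxy-5-methylphenyl)ethanol
Product: 4 2-(2-chloro-5-methoxy-3-methylphenyl)ethanol
Conditions: NCS, HCl (cat.), MeCN, rt
Reagents that add atoms: N-chlorosuccinimide, ClN1C(=O)CCC1=O
Why: Electrophilic aromatic chlorination of a 3,5-dialkylanisole should go para to the methoxy group, the position between the methyl group and the side chain, as in the chlorination of 3,5-dimethylanisole.

Step 3
Reactants: 4 2-(2-chloro-5-methoxy-3-methylphenyl)ethanol
Product: 5 1-(2-bromoethyl)-2-chloro-5-methoxy-3-methylbenzene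
Conditions: CBr4, PPh3, CH2Cl2, 0 °C
Reagents that add atoms: carbon tetrabromide, BrC(Br)(Br)Br
Why: The Appel reaction converts a primary alcohol into the bromide under neutral conditions that leave the aryl chloride and the ether untouched.

Step 4
Reactants: 6 methyl (R)-2,2-dimethyl-1,3-dioxolane-4-carboxylate
Product: 8 (R)-1-(2,2-dimethyl-1,3-dioxolan-4-yl)ethan-1-one, via Weinreb amide 7 (not isolated)
Conditions: MeNH(OMe)·HCl, i-PrMgCl, THF, −20 °C; then MeMgBr, 0 °C; aq. NH4Cl
Reagents that add atoms: methylmagnesium bromide, C[Mg]Br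
Why: One-pot Weinreb amide formation and Grignard addition should stop at the ketone through the stable chelated tetrahedral intermediate, and the cold, brief conditions should preserve the α-stereocentre.

Step 5
Reactants: 5 1-(2-bromoethyl)-2-chloro-5-methoxy-3-methylbenzene; 8 (R)-1-(2,2-dimethyl-1,3-dioxolan-4-yl)ethan-1-one
Product: 11 (2R)-2-[(4R)-2,2-dimethyl-1,3-dioxolan-4-yl]-6-methoxy-2,8-dimethylchromane, via alkyl Grignard reagent 9 (not isolated), via tertiary magnesium alkoxide 10 (not isolated)
Conditions: 5, Mg, THF, rt; 8, THF, −78 → 0 °C; then NaOt-Bu, t-BuXPhos Pd G3 (cat.), toluene, 90 °C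
Reagents that add atoms: none
Why: Magnesium should insert only into the alkyl C–Br bond (the hindered, electron-rich aryl chloride is inert), and Grignard reagent 9 should add to ketone 8 through the five-membered Cram chelate in which Mg bridges the carbonyl oxygen and the α-oxygen of the dioxolane, so that the new C2–C3 bond forms on the carbonyl face next to the α-hydrogen; NaOt-Bu then converts alkoxide 10 into the sodium alkoxide, which should undergo Pd(0)-catalysed intramolecular O-arylation (oxidative addition into C–Cl, alkoxide binding, C–O reductive elimination). The closest known reaction types are chelation-controlled Grignard addition to α-alkoxy ketones and Buchwald-type intramolecular etherification of tertiary alcohols with aryl halides to give chromans, here run in one pot. The dihydropyran ring is closed in the second event by C–O reductive elimination from a six-membered aryl–Pd alkoxide, so the whole operation is formally a [4+2] annulation of the ketone C=O with a 2-arylethyl unit. The new stereocentre C2 is controlled by the bought (R)-dioxolane stereocentre through 1,2-induction in the chelate. The step needs facial selectivity (chelate over Felkin-type or β-chelate addition, favoured by a ketone with an α-ether oxygen and a magnesium counter-ion), chemoselective metalation (alkyl bromide over aryl chloride) and etherification without β-hydride loss, which the fully substituted carbinol carbon rules out.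

Step 6
Reactants: 11 (2R)-2-[(4R)-2,2-dimethyl-1,3-dioxolan-4-yl]-6-methoxy-2,8-dimethylchromane
Product: 13 (R)-6-methoxy-2,8-dimethylchromane-2-carbaldehyde, via diol 12 (not isolated)
Conditions: AcOH/H2O (4:1), 45 °C; concentrate; then NaIO4, THF/H2O, 0 °C
Reagents that add atoms: none
Why: Acetal hydrolysis and periodate glycol cleavage remove the directing stereocentre and leave an aldehyde that cannot epimerise because its α-carbon is fully substituted.

Step 7
Reactants: 14 3-methylcyclohex-2-en-1-one; 15 (3-bromopropoxy)(tert-butyl)dimethylsilane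
Product: 18 (3R)-3-[3-(tert-butyldimethylsilyloxy)propyl]-2,3-dimethylcyclohexan-1-one, via alkyl Grignard reagent 16 (not isolated), via magnesium enolate 17 (not isolated)
Conditions: 15, Mg, Et2O; 14, Cu(OTf)2 (cat.), chiral imidazolinium salt (NHC precursor, cat.), Et2O, −30 °C; then MeI, DMPU, −30 °C → rt
Reagents that add atoms: iodomethane, CI
Why: Copper/NHC-catalysed asymmetric conjugate addition of Grignard reagents to 3-methylcyclohexenone sets the quaternary centre (the later C7a) under catalyst control, with the ligand enantiomer chosen to give the (R) product, and the regiodefined magnesium enolate is methylated in situ at C2.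

Step 8
Reactants: 18 (3R)-3-[3-(tert-butyldimethylsilyloxy)propyl]-2,3-dimethylcyclohexan-1-one
Product: 19 (3R)-3-(3-bromopropyl)-2,3-dimethylcyclohexan-1-one
Conditions: Ph3PBr2, CH2Cl2, 0 °C → rt
Reagents that add atoms: dibromotriphenylphosphorane, BrP(Br)(c1ccccc1)(c1ccccc1)c1ccccc1
Why: Dibromotriphenylphosphorane converts a primary silyl ether directly into the bromide via an alkoxyphosphonium ion, so no separate deprotection is needed.

Step 9
Reactants: 19 (3R)-3-(3-bromopropyl)-2,3-dimethylcyclohexan-1-one
Product: 20 (3aS,7aS)-3a,7a-dimethyloctahydro-4H-inden-4-one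
Conditions: KOt-Bu, t-BuOH/THF, rt
Reagents that add atoms: none
Why: Under equilibrating conditions the more substituted enolate should close the cyclopentane by 5-exo-tet alkylation, and because the tether must reach the enolate from the face on which it sits, the ring fusion is cis and C3a is relayed from C7a.

Step 10
Reactants: 20 (3aS,7aS)-3a,7a-dimethyloctahydro-4H-inden-4-one
Product: 21 (3aS,7aS)-3a,7a-dimethyl-1,2,3,3a,7,7a-hexahydro-4H-inden-4-one
Conditions: IBX, DMSO/toluene, 70 °C
Reagents that add atoms: none
Why: IBX dehydrogenation of a ketone to the enone can only occur toward C5–C6, because the other α-carbon is quaternary.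

Step 11
Reactants: 21 (3aS,7aS)-3a,7a-dimethyl-1,2,3,3a,7,7a-hexahydro-4H-inden-4-one
Product: 22 (3aS,7aS)-5,6-epoxy-3a,7a-dimethyloctahydro-4H-inden-4-one
Conditions: 30% H2O2, NaOH, MeOH, 0 °C
Reagents that add atoms: hydrogen peroxide, OO
Why: Weitz–Scheffer nucleophilic epoxidation of the cis-disubstituted enone should occur on the convex face, and the epoxide configuration is of no consequence.

Step 12
Reactants: 22 (3aS,7aS)-5,6-epoxy-3a,7a-dimethyloctahydro-4H-inden-4-one
Product: 23 (3aS,7aS)-3a,7a-dimethylhexahydro-1H-indene-4,6(5H)-dione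
Conditions: Pd(PPh3)4 (cat.), dppe (cat.), toluene, 100 °C
Reagents that add atoms: none
Why: Pd(0)-catalysed isomerisation of an α,β-epoxy ketone gives the β-diketone and so places the second carbonyl at C6.

Step 13
Reactants: 23 (3aS,7aS)-3a,7a-dimethylhexahydro-1H-indene-4,6(5H)-dione
Product: 24 (3aS,7aS)-3a,7a-dimethyl-5-(2-methylallyl)hexahydro-1H-indene-4,6(5H)-dione
Conditions: methyl 2-methylallyl carbonate, Pd(PPh3)4 (cat.), THF, rt
Reagents that add atoms: methyl 2-methylallyl carbonate, COC(=O)OCC(C)=C
Why: Tsuji–Trost allylation of a cyclic 1,3-dione under neutral conditions should give the C-allylated product at C5, because any O-allyl product re-ionises and funnels to carbon.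

Step 14
Reactants: 24 (3aS,7aS)-3a,7a-dimethyl-5-(2-methylallyl)hexahydro-1H-indene-4,6(5H)-dione
Product: 25 (3aS,7aS)-3a,7a-dimethyl-5-(2-methylallyl)-4-oxo-2,3,3a,4,7,7a-hexahydro-1H-inden-6-yl trifluoromethanesulfonate
Conditions: Tf2O, pyridine, CH2Cl2, −78 → 0 °C
Reagents that add atoms: triflic anhydride, O=S(=O)(C(F)(F)F)OS(=O)(=O)C(F)(F)F
Why: O-Sulfonylation of the dione enolate should occur at the C6 oxygen, which is flanked by a CH2 group, rather than at the C4 oxygen next to the quaternary C3a, giving the β-triflyloxy enone with the carbonyl at C4.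

Step 15
Reactants: 25 (3aS,7aS)-3a,7a-dimethyl-5-(2-methylallyl)-4-oxo-2,3,3a,4,7,7a-hexahydro-1H-inden-6-yl trifluoromethanesulfonate; 13 (R)-6-methoxy-2,8-dimethylchromane-2-carbaldehyde
Product: 26 (3aS,7aS)-6-{hydroxy[(2R)-6-methoxy-2,8-dimethylchroman-2-yl]methyl}-3a,7a-dimethyl-5-(2-methylallyl)-1,2,3,3a,7,7a-hexahydro-4H-inden-4-one
Conditions: CrCl2, NiCl2 (cat.), DMF, rt
Reagents that add atoms: none
Why: The Nozaki–Hiyama–Kishi reaction adds the alkenylchromium species from an enol triflate to an aldehyde chemoselectively in the presence of ketones, and the carbinol configuration does not matter because the oxygen is removed in step 17.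

Step 16
Reactants: 26 (3aS,7aS)-6-{hydroxy[(2R)-6-methoxy-2,8-dimethylchroman-2-yl]methyl}-3a,7a-dimethyl-5-(2-methylallyl)-1,2,3,3a,7,7a-hexahydro-4H-inden-4-one
Product: 27 acetate of 26
Conditions: Ac2O, DMAP, Et3N, CH2Cl2, rt
Reagents that add atoms: acetic anhydride, CC(=O)OC(C)=O
Why: DMAP-catalysed acetylation turns the γ-hydroxy group of the enone into a leaving group for reductive cleavage.

Step 17
Reactants: 27 acetate of 26
Product: 28 (3aS,7aS)-6-{[(2R)-6-methoxy-2,8-dimethylchroman-2-yl]methyl}-3a,7a-dimethyl-5-(2-methylallyl)-1,2,3,3a,7,7a-hexahydro-4H-inden-4-one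
Conditions: SmI2, THF/MeOH, −78 °C; aq. NH4Cl; then DBU (cat.), CH2Cl2, rt
Reagents that add atoms: none
Why: Samarium diiodide reduction of a γ-acetoxy enone expels acetate to give a dienolate whose protonation removes the oxygen, and the DBU treatment should bring any deconjugated isomer back to the tetrasubstituted conjugated enone.

Step 18
Reactants: 28 (3aS,7aS)-6-{[(2R)-6-methoxy-2,8-dimethylchroman-2-yl]methyl}-3a,7a-dimethyl-5-(2-methylallyl)-1,2,3,3a,7,7a-hexahydro-4H-inden-4-one
Product: 29 (3aS,7aS)-5-(2-hydroxy-2-methylpropyl)-6-{[(2R)-6-methoxy-2,8-dimethylchroman-2-yl]methyl}-3a,7a-dimethyl-1,2,3,3a,7,7a-hexahydro-4H-inden-4-one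
Conditions: Co(acac)2 (cat.), PhSiH3, O2 (1 atm), i-PrOH, rt; then Na2S2O3 (aq.)
Reagents that add atoms: dioxygen, O=O
Why: Mukaiyama hydration delivers a hydrogen atom to the terminal carbon of the 1,1-disubstituted alkene and oxygen to the tertiary radical, and the hindered, electron-poor tetrasubstituted enone should be a much poorer hydrogen-atom acceptor.

## Compound list

1 | 1-bromo-3-methoxy-5-methylbenzene | COc1cc(C)cc(Br)c1 | starting material
2 | (3-methoxy-5-methylphenyl)magnesium bromide | COc1cc(C)cc([Mg]Br)c1 | intermediate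
3 | 2-(3-methoxy-5-methylphenyl)ethanol | COc1cc(C)cc(CCO)c1 | intermediate
4 | 2-(2-chloro-5-methoxy-3-methylphenyl)ethanol | COc1cc(C)c(Cl)c(CCO)c1 | intermediate
5 | 1-(2-bromoethyl)-2-chloro-5-methoxy-3-methylbenzene | COc1cc(C)c(Cl)c(CCBr)c1 | intermediate
6 | methyl (R)-2,2-dimethyl-1,3-dioxolane-4-carboxylate | COC(=O)[C@H]1COC(C)(C)O1 | starting material
7 | (R)-N-methoxy-N,2,2-trimethyl-1,3-dioxolane-4-carboxamide | CON(C)C(=O)[C@H]1COC(C)(C)O1 | intermediate
8 | (R)-1-(2,2-dimethyl-1,3-dioxolan-4-yl)ethan-1-one | CC(=O)[C@H]1COC(C)(C)O1 | intermediate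
9 | [2-(2-chloro-5-methoxy-3-methylphenyl)ethyl]magnesium bromide | COc1cc(C)c(Cl)c(CC[Mg]Br)c1 | intermediate
10 | bromomagnesium (2R)-4-(2-chloro-5-methoxy-3-methylphenyl)-2-[(4R)-2,2-dimethyl-1,3-dioxolan-4-yl]butan-2-olate | COc1cc(C)c(Cl)c(CC[C@](C)([C@H]2COC(C)(C)O2)O[Mg]Br)c1 | intermediate
11 | (2R)-2-[(4R)-2,2-dimethyl-1,3-dioxolan-4-yl]-6-methoxy-2,8-dimethylchromane | COc1cc(C)c2c(c1)CC[C@](C)([C@H]1COC(C)(C)O1)O2 | intermediate
12 | (1R)-1-[(2R)-6-methoxy-2,8-dimethylchroman-2-yl]ethane-1,2-diol | COc1cc(C)c2c(c1)CC[C@](C)([C@H](O)CO)O2 | intermediate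
13 | (R)-6-methoxy-2,8-dimethylchromane-2-carbaldehyde | COc1cc(C)c2c(c1)CC[C@](C)(C=O)O2 | intermediate
14 | 3-methylcyclohex-2-en-1-one | CC1=CC(=O)CCC1 | starting material
15 | (3-bromopropoxy)(tert-butyl)dimethylsilane | CC(C)(C)[Si](C)(C)OCCCBr | starting material
16 | [3-(tert-butyldimethylsilyloxy)propyl]magnesium bromide | CC(C)(C)[Si](C)(C)OCCC[Mg]Br | intermediate
17 | bromomagnesium enolate of (R)-3-[3-(tert-butyldimethylsilyloxy)propyl]-3-methylcyclohexanone | C1CC(O[Mg]Br)=C[C@@](C)(CCCO[Si](C)(C)C(C)(C)C)C1 | intermediate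
18 | (3R)-3-[3-(tert-butyldimethylsilyloxy)propyl]-2,3-dimethylcyclohexan-1-one (C2 epimers) | C1CC(=O)C(C)[C@@](C)(CCCO[Si](C)(C)C(C)(C)C)C1 | intermediate
19 | (3R)-3-(3-bromopropyl)-2,3-dimethylcyclohexan-1-one (C2 epimers) | C1CC(=O)C(C)[C@@](C)(CCCBr)C1 | intermediate
20 | (3aS,7aS)-3a,7a-dimethyloctahydro-4H-inden-4-one | C1CC(=O)[C@@]2(C)CCC[C@@]2(C)C1 | intermediate
21 | (3aS,7aS)-3a,7a-dimethyl-1,2,3,3a,7,7a-hexahydro-4H-inden-4-one | C1=CC(=O)[C@@]2(C)CCC[C@@]2(C)C1 | intermediate
22 | (3aS,7aS)-5,6-epoxy-3a,7a-dimethyloctahydro-4H-inden-4-one (epoxide configuration not defined) | C12OC1C(=O)[C@@]3(C)CCC[C@@]3(C)C2 | intermediate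
23 | (3aS,7aS)-3a,7a-dimethylhexahydro-1H-indene-4,6(5H)-dione | O=C1CC(=O)[C@@]2(C)CCC[C@@]2(C)C1 | intermediate
24 | (3aS,7aS)-3a,7a-dimethyl-5-(2-methylallyl)hexahydro-1H-indene-4,6(5H)-dione (C5 enolisable) | O=C1C(CC(C)=C)C(=O)[C@@]2(C)CCC[C@@]2(C)C1 | intermediate
25 | (3aS,7aS)-3a,7a-dimethyl-5-(2-methylallyl)-4-oxo-2,3,3a,4,7,7a-hexahydro-1H-inden-6-yl trifluoromethanesulfonate | FC(F)(F)S(=O)(=O)OC1=C(CC(C)=C)C(=O)[C@@]2(C)CCC[C@@]2(C)C1 | intermediate
26 | (3aS,7aS)-6-{hydroxy[(2R)-6-methoxy-2,8-dimethylchroman-2-yl]methyl}-3a,7a-dimethyl-5-(2-methylallyl)-1,2,3,3a,7,7a-hexahydro-4H-inden-4-one (carbinol epimers) | COc1cc(C)c2c(c1)CC[C@](C)(C(O)C1=C(CC(C)=C)C(=O)[C@@]3(C)CCC[C@@]3(C)C1)O2 | intermediate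
27 | acetate of 26 (carbinol epimers) | COc1cc(C)c2c(c1)CC[C@](C)(C(OC(C)=O)C1=C(CC(C)=C)C(=O)[C@@]3(C)CCC[C@@]3(C)C1)O2 | intermediate
28 | (3aS,7aS)-6-{[(2R)-6-methoxy-2,8-dimethylchroman-2-yl]methyl}-3a,7a-dimethyl-5-(2-methylallyl)-1,2,3,3a,7,7a-hexahydro-4H-inden-4-one | COc1cc(C)c2c(c1)CC[C@](C)(CC1=C(CC(C)=C)C(=O)[C@@]3(C)CCC[C@@]3(C)C1)O2 | intermediate
29 | (3aS,7aS)-5-(2-hydroxy-2-methylpropyl)-6-{[(2R)-6-methoxy-2,8-dimethylchroman-2-yl]methyl}-3a,7a-dimethyl-1,2,3,3a,7,7a-hexahydro-4H-inden-4-one | COc1cc(C)c2c(c1)CC[C@](C)(CC1=C(CC(C)(C)O)C(=O)[C@@]3(C)CCC[C@@]3(C)C1)O2 | target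

## Step count and risks

Total steps: 18. Longest linear sequence: 12 (steps 7–18).

Steps most likely to fail:

1. Step 5. Facial selectivity may erode if addition through a non-chelated or β-chelated transition state competes, and the O-arylation may stall in the presence of magnesium salts. Fallback: this sets out from 5 and returns at 13. Grignard reagent 9 is added to ethyl pyruvate (THF, −78 °C) to give the racemic hydroxy ester F1. Pd-catalysed intramolecular O-arylation (t-BuXPhos Pd G3, Cs2CO3, toluene, 90 °C) gives the racemic chroman ester F2. Preparative chromatography on a chiral stationary phase gives the (R)-ester F3, and DIBAL-H (CH2Cl2, −78 °C) reduces it to aldehyde 13. Here C2 is obtained by separation instead of by induction.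

2. Step 7. The functionalised Grignard reagent may give insufficient enantioselectivity in the conjugate addition, and C-methylation of the magnesium enolate may be incomplete. Fallback: this sets out from 15 and returns at 18. Grignard reagent 16 is added to 3-ethoxycyclohex-2-en-1-one and the adduct is hydrolysed with dilute acid (Stork–Danheiser transposition) to give the 3-substituted enone F4. Copper/phosphoramidite-catalysed conjugate addition of trimethylaluminium, with the aluminium enolate trapped by acetic anhydride, gives the enol acetate F5. MeLi (2 equiv) followed by MeI then gives 18. The quaternary centre is thus made by methyl transfer to a 3-alkyl enone.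

3. Step 17. The reductive C–O cleavage may leave the double bond out of conjugation, or the ketone may be over-reduced. Fallback: this sets out from 26 and returns at 28. Alcohol 26 is treated with 1,1′-thiocarbonyldiimidazole (DMAP, toluene, 80 °C) to give the thiocarbonylimidazolide F6. Bu3SnH/AIBN (toluene, 100 °C) effects Barton–McCombie deoxygenation through the allylic radical, and a catalytic DBU treatment gives 28.

## Further compounds

F1 | step 5 | ethyl 4-(2-chloro-5-methoxy-3-methylphenyl)-2-hydroxy-2-methylbutanoate (racemic) | CCOC(=O)C(C)(O)CCc1cc(OC)cc(C)c1Cl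
F2 | step 5 | ethyl 6-methoxy-2,8-dimethylchromane-2-carboxylate (racemic) | CCOC(=O)C1(C)CCc2cc(OC)cc(C)c2O1
F3 | step 5 | ethyl (R)-6-methoxy-2,8-dimethylchromane-2-carboxylate | COc1cc(C)c2c(c1)CC[C@](C)(C(=O)OCC)O2
F4 | step 7 | 3-[3-(tert-butyldimethylsilyloxy)propyl]cyclohex-2-en-1-one | O=C1C=C(CCCO[Si](C)(C)C(C)(C)C)CCC1
F5 | step 7 | (R)-3-[3-(tert-butyldimethylsilyloxy)propyl]-3-methylcyclohex-1-en-1-yl acetate | C1CC(OC(C)=O)=C[C@@](C)(CCCO[Si](C)(C)C(C)(C)C)C1
F6 | step 17 | O-thiocarbonylimidazolide of 26 | COc1cc(C)c2c(c1)CC[C@](C)(C(OC(=S)n1ccnc1)C1=C(CC(C)=C)C(=O)[C@@]3(C)CCC[C@@]3(C)C1)O2
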